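**Plan**
- Cuts, in retrosynthetic order: the C1–O ester; the 2,4-disubstituted oxazole at O1–C5 and at its C2–N3 amide (cyclodehydration of an α-amido aldehyde made from 2-(oxazol-5-yl)acetic acid); the bond from C1 to oxazole C4 (isocyanoacetate aldol).
- Enabling feature: C1(O)–C4(N3)–C5 of the 2,4-disubstituted oxazole is a hidden β-hydroxy-α-amino acid (C1 = carbinol, ring C4 = α-carbon, N3 = amine, C5 = carboxyl carbon), and C3–C6 is 2-deoxy-L-fucose.
- Forward: di-O-acetyl-L-fucal is opened to the tribenzyl aldehyde; the gold-catalysed aldol closes a sacrificial trans-oxazoline, which is then opened; N-acylation, ester-to-aldehyde reduction and cyclodehydration build the 2,4-disubstituted oxazole; the 5-substituted oxazole arrives ready-made in the acid.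
- Stereochemistry: C3, C4, C5 come from the chiral pool; C1 (R) comes from the chiral ferrocenylphosphine–gold catalyst; the α-carbon becomes aromatic, so its configuration is irrelevant.

Key step: step 6

Remark (assumption): 2-(1,3-oxazol-5-yl)acetic acid is treated as a purchasable building block; side-chain carbons are numbered C1 (oxazolyl carbinol) to C6 (methyl).

Step 1
Reactants: 1 3,4-di-O-acetyl-L-fucal
Product: 2 3,4-di-O-acetyl-2-deoxy-L-fucopyranose (anomer mixture)
Conditions: PPh3·HBr (cat.), H2O, THF, rt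
Reagents that add atoms: water, O
Why: Acid-catalysed glycal hydration protonates C2 of the enol ether and water traps the oxocarbenium ion, giving the 2-deoxy hemiacetal without touching C3–C5.

Step 2
Reactants: 2 3,4-di-O-acetyl-2-deoxy-L-fucopyranose
Product: 3 2-deoxy-L-fucose (2,6-dideoxy-L-lyxo-hexopyranose)
Conditions: NaOMe (cat.), MeOH, rt; then Amberlite IR-120 (H+)
Reagents that add atoms: none
Why: Zemplén transesterification removes both acetates under catalytic methoxide and leaves the three stereocentres untouched.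

Step 3
Reactants: 3 2-deoxy-L-fucose
Product: 4 (2S,3R,4S)-1-(1,3-dithian-2-yl)pentane-2,3,4-triol
Conditions: HS(CH2)3SH, conc. HCl, 0 °C
Reagents that add atoms: propane-1,3-dithiol, SCCCS
Why: Acid-promoted dithioacetalisation (mercaptalation, standard for 2-deoxy sugars) traps the open-chain aldehyde form as the 1,3-dithiane and frees all three hydroxyls.

Step 4
Reactants: 4 (2S,3R,4S)-1-(1,3-dithian-2-yl)pentane-2,3,4-triol
Product: 5 2-[(2S,3R,4S)-2,3,4-tris(benzyloxy)pentyl]-1,3-dithiane
Conditions: NaH, BnBr, TBAI (cat.), DMF, 0 °C → rt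
Reagents that add atoms: benzyl bromide, BrCc1ccccc1
Why: Williamson etherification of the three alkoxides; the dithiane C–H is far too weakly acidic to compete under NaH/DMF.

Step 5
Reactants: 5 2-[(2S,3R,4S)-2,3,4-tris(benzyloxy)pentyl]-1,3-dithiane
Product: 6 (3S,4R,5S)-3,4,5-tris(benzyloxy)hexanal
Conditions: MeI, CaCO3, MeCN/H2O (4:1), 45 °C
Reagents that add atoms: water, O
Why: Alkylative dithioacetal hydrolysis (S-methylation, then attack of water on the sulfonium) unmasks the aldehyde, and the carbonate buffer keeps the β-benzyloxy aldehyde from eliminating.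

Step 6
Reactants: 6 (3S,4R,5S)-3,4,5-tris(benzyloxy)hexanal; 7 methyl isocyanoacetate
Product: 8 methyl (4S,5R)-5-[(2S,3R,4S)-2,3,4-tris(benzyloxy)pentyl]-4,5-dihydro-1,3-oxazole-4-carboxylate
Conditions: [Au(c-HexNC)2]BF4 (1 mol %), (R)-N-methyl-N-[2-(morpholin-4-yl)ethyl]-1-[(S)-1′,2-bis(diphenylphosphino)ferrocenyl]ethylamine (1.1 mol %), CH2Cl2, rt
Reagents that add atoms: none
Why: The pendant morpholine of the ligand deprotonates the gold-bound isocyanoacetate to an ion-paired enolate, which adds through its α-carbon to the aldehyde carbonyl of 6, and the resulting alkoxide attacks the metal-activated isocyanide carbon before protodeauration releases the oxazoline. The closest known reaction is the gold(I)/ferrocenylphosphine-catalysed asymmetric aldol of isocyanoacetates with aldehydes, which tolerates aliphatic aldehydes. The one ring formed, the 4,5-dihydro-1,3-oxazole, closes by 5-endo-dig attack of oxygen on the isocyanide carbon. Ring C5 (target C1, R) is set by the ligand, whose (R)-central/(S)-planar form is the one expected to deliver (4S,5R)-oxazolines from simple aldehydes, and ring C4 (S) follows from the trans preference of the cyclisation and is erased later. The step needs catalyst-controlled choice of the aldehyde face against any 1,3-bias from the C3 benzyloxy group; the substrate helps because it has no α-stereocentre, its benzyl ethers do not bind the soft gold centre, and no Lewis acid is present to organise a chelated or dipole-controlled transition state. Any cis isomer, whose C5 may be epimeric, would be removed by chromatography at this stage.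

Step 7
Reactants: 8 methyl (4S,5R)-5-[(2S,3R,4S)-2,3,4-tris(benzyloxy)pentyl]-4,5-dihydro-1,3-oxazole-4-carboxylate
Product: 9 methyl (2S,3R,5S,6R,7S)-2-amino-5,6,7-tris(benzyloxy)-3-hydroxyoctanoate hydrochloride
Conditions: conc. HCl, MeOH, 50 °C
Reagents that add atoms: hydrogen chloride, Cl
Why: Acid-catalysed solvolysis of the cyclic imidate (oxazoline hydrolysis/methanolysis) expels ring C2 as methyl formate and frees the threo amino alcohol as its ammonium salt without breaking a bond at either stereocentre, while benzyl ethers and the methyl ester tolerate methanolic HCl.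

Step 8
Reactants: 9 methyl (2S,3R,5S,6R,7S)-2-amino-5,6,7-tris(benzyloxy)-3-hydroxyoctanoate hydrochloride; 10 2-(1,3-oxazol-5-yl)acetic acid
Product: 11 methyl (2S,3R,5S,6R,7S)-5,6,7-tris(benzyloxy)-3-hydroxy-2-[2-(1,3-oxazol-5-yl)acetamido]octanoate
Conditions: EDC·HCl, HOBt, N-methylmorpholine, CH2Cl2/DMF, 0 °C → rt
Reagents that add atoms: none
Why: Carbodiimide/HOBt amide coupling acylates the primary amine much faster than the hindered secondary alcohol, so the β-hydroxy amide should form chemoselectively.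

Step 9
Reactants: 11 methyl (2S,3R,5S,6R,7S)-5,6,7-tris(benzyloxy)-3-hydroxy-2-[2-(1,3-oxazol-5-yl)acetamido]octanoate
Product: 12 methyl (2S,3R,5S,6R,7S)-5,6,7-tris(benzyloxy)-3-[(tert-butyldimethylsilyl)oxy]-2-[2-(1,3-oxazol-5-yl)acetamido]octanoate
Conditions: TBSOTf, 2,6-lutidine, CH2Cl2, 0 °C
Reagents that add atoms: tert-butyldimethylsilyl trifluoromethanesulfonate, CC(C)(C)[Si](C)(C)OS(=O)(=O)C(F)(F)F
Why: Silyl triflate/lutidine silylation turns the only hydroxyl into a TBS ether that masks the C1 oxygen through reduction and cyclodehydration and is a poor leaving group for β-elimination.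

Step 10
Reactants: 12 methyl (2S,3R,5S,6R,7S)-5,6,7-tris(benzyloxy)-3-[(tert-butyldimethylsilyl)oxy]-2-[2-(1,3-oxazol-5-yl)acetamido]octanoate
Product: 13 N-[(2S,3R,5S,6R,7S)-5,6,7-tris(benzyloxy)-3-[(tert-butyldimethylsilyl)oxy]-1-oxooctan-2-yl]-2-(1,3-oxazol-5-yl)acetamide
Conditions: DIBAL-H (2.5 equiv), CH2Cl2, −78 °C; Rochelle salt work-up
Reagents that add atoms: none
Why: Partial ester reduction with DIBAL-H at −78 °C should stop at the aluminium hemiacetal (held by the neighbouring amidate and silyloxy oxygens), which collapses to the α-amido aldehyde on work-up as is routine for N-acyl O-silyl serine and threonine esters; the α-centre may epimerise without consequence and the crude aldehyde is used at once.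

Step 11
Reactants: 13 N-[(2S,3R,5S,6R,7S)-5,6,7-tris(benzyloxy)-3-[(tert-butyldimethylsilyl)oxy]-1-oxooctan-2-yl]-2-(1,3-oxazol-5-yl)acetamide
Product: 15 4-[(1R,3S,4R,5S)-3,4,5-tris(benzyloxy)-1-[(tert-butyldimethylsilyl)oxy]hexyl]-2-(1,3-oxazol-5-ylmethyl)-1,3-oxazole, via 5-bromooxazoline 14 (not isolated)
Conditions: PPh3, (BrCCl2)2, 2,6-di-tert-butyl-4-methylpyridine, CH2Cl2, 0 °C → rt; then DBU, MeCN, rt
Reagents that add atoms: none
Why: Robinson–Gabriel-type cyclodehydration in the Wipf variant for α-amido aldehydes: the amide oxygen adds to the aldehyde, the phosphonium reagent converts the resulting 5-hydroxyoxazoline into the 5-bromooxazoline, and DBU-induced loss of HBr aromatises it to the 2,4-disubstituted oxazole, erasing the α-stereocentre.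

Step 12
Reactants: 15 4-[(1R,3S,4R,5S)-3,4,5-tris(benzyloxy)-1-[(tert-butyldimethylsilyl)oxy]hexyl]-2-(1,3-oxazol-5-ylmethyl)-1,3-oxazole
Product: 16 (1R,3S,4R,5S)-3,4,5-tris(benzyloxy)-1-[2-(1,3-oxazol-5-ylmethyl)-1,3-oxazol-4-yl]hexan-1-ol
Conditions: HF·pyridine, pyridine/THF, 0 °C → rt
Reagents that add atoms: none
Why: Fluoride-driven desilylation cleaves only the Si–O bond, so the C1 carbinol is freed with retention while benzyl ethers and both oxazoles are inert to buffered HF·pyridine.

Step 13
Reactants: 16 (1R,3S,4R,5S)-3,4,5-tris(benzyloxy)-1-[2-(1,3-oxazol-5-ylmethyl)-1,3-oxazol-4-yl]hexan-1-ol; 17 14-methylpentadecanoic acid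
Product: 18 (1R,3S,4R,5S)-3,4,5-tris(benzyloxy)-1-[2-(1,3-oxazol-5-ylmethyl)-1,3-oxazol-4-yl]hexyl 14-methylpentadecanoate
Conditions: EDC·HCl, DMAP, CH2Cl2, rt
Reagents that add atoms: none
Why: Steglich esterification (carbodiimide activation, DMAP acyl transfer) acylates the only free hydroxyl at oxygen, so C1 keeps its R configuration.

Step 14
Reactants: 18 (1R,3S,4R,5S)-3,4,5-tris(benzyloxy)-1-[2-(1,3-oxazol-5-ylmethyl)-1,3-oxazol-4-yl]hexyl 14-methylpentadecanoate
Product: 19 (1R,3S,4R,5S)-3,4,5-trihydroxy-1-[2-(1,3-oxazol-5-ylmethyl)-1,3-oxazol-4-yl]hexyl 14-methylpentadecanoate (CNP0273575.1)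
Conditions: H2 (1 atm), Pd(OH)2/C, EtOAc/MeOH, rt
Reagents that add atoms: none
Why: Palladium-catalysed hydrogenolysis cleaves the three benzyl ethers to toluene while the aliphatic ester and the oxazoles should not be reduced at 1 atm in neutral solvent, and the reaction is stopped as soon as the triol has formed to spare the oxazolyl-carbinol C–O bond.

**Compound list**
1 | 3,4-di-O-acetyl-L-fucal | C[C@@H]1OC=C[C@H](OC(C)=O)[C@@H]1OC(C)=O | starting material
2 | 3,4-di-O-acetyl-2-deoxy-L-fucopyranose (anomer mixture) | C[C@@H]1OC(O)C[C@H](OC(C)=O)[C@@H]1OC(C)=O | intermediate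
3 | 2-deoxy-L-fucose (pyranose form) | C[C@@H]1OC(O)C[C@H](O)[C@@H]1O | intermediate
4 | (2S,3R,4S)-1-(1,3-dithian-2-yl)pentane-2,3,4-triol | C1CSC(SC1)C[C@H](O)[C@H](O)[C@H](C)O | intermediate
5 | 2-[(2S,3R,4S)-2,3,4-tris(benzyloxy)pentyl]-1,3-dithiane | C1CSC(SC1)C[C@H](OCc1ccccc1)[C@H](OCc1ccccc1)[C@H](C)OCc1ccccc1 | intermediate
6 | (3S,4R,5S)-3,4,5-tris(benzyloxy)hexanal | O=CC[C@H](OCc1ccccc1)[C@H](OCc1ccccc1)[C@H](C)OCc1ccccc1 | intermediate
7 | methyl isocyanoacetate | [C-]#[N+]CC(=O)OC | starting material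
8 | methyl (4S,5R)-5-[(2S,3R,4S)-2,3,4-tris(benzyloxy)pentyl]-4,5-dihydro-1,3-oxazole-4-carboxylate | COC(=O)[C@H]1N=CO[C@@H]1C[C@H](OCc2ccccc2)[C@H](OCc2ccccc2)[C@H](C)OCc2ccccc2 | intermediate
9 | methyl (2S,3R,5S,6R,7S)-2-amino-5,6,7-tris(benzyloxy)-3-hydroxyoctanoate hydrochloride | COC(=O)[C@@H](N)[C@H](O)C[C@H](OCc1ccccc1)[C@H](OCc1ccccc1)[C@H](C)OCc1ccccc1.Cl | intermediate
10 | 2-(1,3-oxazol-5-yl)acetic acid | OC(=O)Cc1cnco1 | starting material
11 | methyl (2S,3R,5S,6R,7S)-5,6,7-tris(benzyloxy)-3-hydroxy-2-[2-(1,3-oxazol-5-yl)acetamido]octanoate | COC(=O)[C@@H](NC(=O)Cc1cnco1)[C@H](O)C[C@H](OCc1ccccc1)[C@H](OCc1ccccc1)[C@H](C)OCc1ccccc1 | intermediate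
12 | methyl (2S,3R,5S,6R,7S)-5,6,7-tris(benzyloxy)-3-[(tert-butyldimethylsilyl)oxy]-2-[2-(1,3-oxazol-5-yl)acetamido]octanoate | COC(=O)[C@@H](NC(=O)Cc1cnco1)[C@H](O[Si](C)(C)C(C)(C)C)C[C@H](OCc1ccccc1)[C@H](OCc1ccccc1)[C@H](C)OCc1ccccc1 | intermediate
13 | N-[(2S,3R,5S,6R,7S)-5,6,7-tris(benzyloxy)-3-[(tert-butyldimethylsilyl)oxy]-1-oxooctan-2-yl]-2-(1,3-oxazol-5-yl)acetamide | O=C[C@@H](NC(=O)Cc1cnco1)[C@H](O[Si](C)(C)C(C)(C)C)C[C@H](OCc1ccccc1)[C@H](OCc1ccccc1)[C@H](C)OCc1ccccc1 | intermediate
14 | 5-bromo-4-[(1R,3S,4R,5S)-3,4,5-tris(benzyloxy)-1-[(tert-butyldimethylsilyl)oxy]hexyl]-2-(1,3-oxazol-5-ylmethyl)-4,5-dihydro-1,3-oxazole (mixture at ring C4 and C5) | BrC1OC(Cc2cnco2)=NC1[C@H](O[Si](C)(C)C(C)(C)C)C[C@H](OCc1ccccc1)[C@H](OCc1ccccc1)[C@H](C)OCc1ccccc1 | intermediate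
15 | 4-[(1R,3S,4R,5S)-3,4,5-tris(benzyloxy)-1-[(tert-butyldimethylsilyl)oxy]hexyl]-2-(1,3-oxazol-5-ylmethyl)-1,3-oxazole | CC(C)(C)[Si](C)(C)O[C@H](C[C@H](OCc1ccccc1)[C@H](OCc1ccccc1)[C@H](C)OCc1ccccc1)c1coc(Cc2cnco2)n1 | intermediate
16 | (1R,3S,4R,5S)-3,4,5-tris(benzyloxy)-1-[2-(1,3-oxazol-5-ylmethyl)-1,3-oxazol-4-yl]hexan-1-ol | O[C@H](C[C@H](OCc1ccccc1)[C@H](OCc1ccccc1)[C@H](C)OCc1ccccc1)c1coc(Cc2cnco2)n1 | intermediate
17 | 14-methylpentadecanoic acid | CC(C)CCCCCCCCCCCCC(=O)O | starting material
18 | (1R,3S,4R,5S)-3,4,5-tris(benzyloxy)-1-[2-(1,3-oxazol-5-ylmethyl)-1,3-oxazol-4-yl]hexyl 14-methylpentadecanoate | CC(C)CCCCCCCCCCCCC(=O)O[C@H](C[C@H](OCc1ccccc1)[C@H](OCc1ccccc1)[C@H](C)OCc1ccccc1)c1coc(Cc2cnco2)n1 | intermediate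
19 | (1R,3S,4R,5S)-3,4,5-trihydroxy-1-[2-(1,3-oxazol-5-ylmethyl)-1,3-oxazol-4-yl]hexyl 14-methylpentadecanoate | CC(C)CCCCCCCCCCCCC(=O)O[C@H](C[C@H](O)[C@H](O)[C@H](C)O)c1coc(Cc2cnco2)n1 | target

**Step count and risks**
Total steps: 14. Longest linear sequence: 14 steps (1 → 19); compounds 7, 10 and 17 enter as purchased.

Steps most likely to fail:

1. Step 6. Facial discrimination at the aldehyde may be insufficient. Open-chain β-alkoxy aldehydes tend toward 1,3-anti addition, whereas the target needs the 1,3-syn relationship between the C1 and C3 oxygens, and unbranched aldehydes are the least selective class for this catalyst. The result would be C1 epimers that are hard to separate. Fallback: move C1 control from the aldol to a ketone reduction. The aldol then only has to build the skeleton, and the material is carried through steps 7–12 whatever its C1 composition. The fallback sets out from alcohol 16. Dess–Martin periodinane with NaHCO3 in CH2Cl2 should give the ketone (3S,4R,5S)-3,4,5-tris(benzyloxy)-1-[2-(1,3-oxazol-5-ylmethyl)-1,3-oxazol-4-yl]hexan-1-one F1. Corey–Bakshi–Shibata reduction with the (S)-methyl oxazaborolidine and BH3·SMe2 in THF at −20 °C (oxazolyl as the large group, CH2 as the small one) should then return the 1R alcohol and rejoin the route at 16. A chelating hydride such as Zn(BH4)2 would push the same 1,3-syn way through the C3 benzyloxy group.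

2. Step 10. The reduction may run on to the primary alcohol, or the α-amido aldehyde may lose silanol by β-elimination during work-up. Fallback: a two-stage redox change from 12. Exhaustive reduction with LiBH4 in THF/MeOH at 0 °C should give the primary alcohol N-[(2R,3R,5S,6R,7S)-5,6,7-tris(benzyloxy)-3-[(tert-butyldimethylsilyl)oxy]-1-hydroxyoctan-2-yl]-2-(1,3-oxazol-5-yl)acetamide F2. Buffered Dess–Martin oxidation then gives the aldehyde, used crude, coming back to the route at 13.

3. Step 14. The ester sits on an oxazol-4-yl carbinol, so hydrogenolysis may also cleave the C1–O bond and strip the fatty acid; alternatively the oxazole nitrogens may inhibit the catalyst and leave partly benzylated material. Fallback: non-reductive debenzylation from 18 with BCl3 and pentamethylbenzene as cation scavenger in CH2Cl2 at −78 °C, where N-complexation of the oxazole should disfavour ionisation at C1. This leads directly to 19 and makes no new compound (F0).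

**Further compounds**
F1 | step 6 | (3S,4R,5S)-3,4,5-tris(benzyloxy)-1-[2-(1,3-oxazol-5-ylmethyl)-1,3-oxazol-4-yl]hexan-1-one | O=C(C[C@H](OCc1ccccc1)[C@H](OCc1ccccc1)[C@H](C)OCc1ccccc1)c1coc(Cc2cnco2)n1
F2 | step 10 | N-[(2R,3R,5S,6R,7S)-5,6,7-tris(benzyloxy)-3-[(tert-butyldimethylsilyl)oxy]-1-hydroxyoctan-2-yl]-2-(1,3-oxazol-5-yl)acetamide | OC[C@@H](NC(=O)Cc1cnco1)[C@H](O[Si](C)(C)C(C)(C)C)C[C@H](OCc1ccccc1)[C@H](OCc1ccccc1)[C@H](C)OCc1ccccc1
F0 | step 14 | none | none
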